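Ring A is cut into a three-carbon unit (C1–C2–C3, acryloyl chloride) and the allyl unit C4–C4a–C8a carried by a carvone-derived ring B, so that both links between them, C1–C8a and C3–C4, form in one Lewis acid domino. An enantioenriched allylsilane is acylated at C8a (anti SE2′, setting the quaternary centre from the silicon-bearing centre) and the alkene so unveiled closes onto the vinyl ketone. The step exploits the 1,4 relation in ring A between C1 (future bromide, delivered as ketone) and C4 (future methylidene) across the C4a–C8a fusion. Singlet oxygen, hydride, an Appel inversion and a late cross-coupling complete the target.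

Key step: step 5

Remarks on the chemistry
- Atom labels follow the naphthalene numbering of the target: C1 (CHBr), C2, C3, C4 (C=CH2), C4a (C–OH), C5, C6 (carries the side chain), C7, C8, C8a (C–CH3).
- The sense of induction of the ferrocenyl ligand in step 4 is to be established on the first run; the ligand enantiomer is the one that gives the (R)-silane.
- C6 comes from (R)-carvone and is never epimerisable after step 3. C8a is set in step 5 from the silicon-bearing centre. Any minor C8a epimer is a diastereomer and should be removable by chromatography after step 5.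

Step 1
Reactants: 1 (R)-carvone
Product: 3 (5R)-2-methyl-5-(prop-1-en-2-yl)cyclohex-1-en-1-yl trifluoromethanesulfonate, via lithium enolate 2 (not isolated)
Conditions: LiBH(s-Bu)3, THF, −78 °C; then PhN(SO2CF3)2, −78 °C to rt
Reagents that add atoms: N-phenyl-bis(trifluoromethanesulfonimide), O=S(=O)(N(c1ccccc1)S(=O)(=O)C(F)(F)F)C(F)(F)F
Why: Conjugate hydride addition of the bulky borohydride to the enone gives the more substituted enolate regiospecifically and O-triflation fixes it as the tetrasubstituted enol triflate, leaving the C5 centre untouched.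

Step 2
Reactants: 3 (5R)-2-methyl-5-(prop-1-en-2-yl)cyclohex-1-en-1-yl trifluoromethanesulfonate
Product: 4 (5R)-5-acetyl-2-methylcyclohex-1-en-1-yl trifluoromethanesulfonate
Conditions: O3 (one equivalent), CH2Cl2–MeOH, −78 °C; then Me2S, −78 °C to rt
Reagents that add atoms: ozone, [O-][O+]=O
Why: Ozonolysis should be chemoselective for the electron-rich 1,1-disubstituted alkene over the electron-poor enol triflate double bond, and the neutral reductive work-up should keep the centre next to the new ketone.

Step 3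
Reactants: 4 (5R)-5-acetyl-2-methylcyclohex-1-en-1-yl trifluoromethanesulfonate
Product: 7 (5R)-2-methyl-5-[(trimethylsilyl)ethynyl]cyclohex-1-en-1-yl trifluoromethanesulfonate, via enol phosphate 5 (not isolated), via lithium acetylide 6 (not isolated)
Conditions: lithium diisopropylamide (1.1 equiv), THF, −78 °C; ClP(O)(OEt)2; lithium diisopropylamide (2.3 equiv), −78 to 0 °C; Me3SiCl
Reagents that add atoms: chlorotrimethylsilane, C[Si](C)(C)Cl
Why: Kinetic enolisation on the methyl side, O-phosphorylation and base-induced elimination of the enol phosphate is the standard methyl ketone to alkyne conversion, and silylation of the acetylide protects the alkyne for steps 4 to 6.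

Step 4
Reactants: 7 (5R)-2-methyl-5-[(trimethylsilyl)ethynyl]cyclohex-1-en-1-yl trifluoromethanesulfonate; 8 (1-chloroethyl)trimethylsilane (racemic)
Product: 10 trimethyl{(1R)-1-[(5R)-2-methyl-5-[(trimethylsilyl)ethynyl]cyclohex-1-en-1-yl]ethyl}silane, via Grignard reagent 9 (not isolated)
Conditions: 8, Mg, Et2O, reflux; then 7, PdCl2(PPFA) (3 mol %, enantiomer as required for 10; PPFA = N,N-dimethyl-1-[2-(diphenylphosphino)ferrocenyl]ethylamine, usual diastereomer), Et2O, 0 °C to rt
Reagents that add atoms: none
Why: Asymmetric Kumada coupling of a racemic, rapidly inverting α-silylalkyl Grignard reagent (dynamic kinetic resolution) is the established route to α-chiral allylsilanes, and here the ligand sets the silicon-bearing centre that controls step 5.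

Step 5
Reactants: 10 trimethyl{(1R)-1-[(5R)-2-methyl-5-[(trimethylsilyl)ethynyl]cyclohex-1-en-1-yl]ethyl}silane; 11 acryloyl chloride
Product: 13 (6R,8aR)-4,8a-dimethyl-6-[(trimethylsilyl)ethynyl]-3,5,6,7,8,8a-hexahydronaphthalen-1(2H)-one, via dienone 12 (not isolated)
Conditions: TiCl4 (1.1 equiv), CH2Cl2, −78 °C; then EtAlCl2 (1.5 equiv), −78 to 0 °C
Reagents that add atoms: none
Why: Proposed new method: the acylium complex of acryloyl chloride is attacked by the γ-carbon (C8a) of the allylsilane in an anti SE2′ Hosomi–Sakurai acylation, which forms C1–C8a, expels Me3SiCl and leaves an exocyclic ethylidene; the Lewis acid-bound vinyl ketone is then attacked at its β-carbon (C3) by the ethylidene carbon (C4), and the tertiary C4a cation loses the C4 proton to give the tetrasubstituted alkene. The closest known reactions are the Hosomi–Sakurai acylation of allylsilanes with acid chlorides and the Lewis acid promoted intramolecular addition of alkenes to enones; their one-pot union as a [3+3] cyclohexanone annulation is the new element. Ring A closes 6-endo-trig with respect to the nucleophilic alkene, through a chair-like 1,5-dien-3-one in which all three enone atoms become ring members. The only new stereocentre, C8a, is controlled by the silicon-bearing centre: A(1,3) strain with the C8a methyl group holds the C–H bond in the alkene plane, so the acylium ion enters anti to silicon, on the face opposite to the C6 alkynyl group. The step needs γ- and not α-acylation (secured by the β-silicon effect), reaction at the allylsilane and not the alkynylsilane (secured by its much higher nucleophilicity at −78 °C), and six- and not four-membered closure (secured by Markovnikov attack of C4 on C3).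

Step 6
Reactants: 13 (6R,8aR)-4,8a-dimethyl-6-[(trimethylsilyl)ethynyl]-3,5,6,7,8,8a-hexahydronaphthalen-1(2H)-one
Product: 15 (4aR,6R,8aR)-4a-hydroxy-8a-methyl-4-methylidene-6-[(trimethylsilyl)ethynyl]octahydronaphthalen-1(2H)-one, via hydroperoxide 14 (not isolated)
Conditions: O2, visible light, 5,10,15,20-tetraphenylporphyrin (cat.), CH2Cl2, 0 °C; then PPh3, 0 °C to rt
Reagents that add atoms: dioxygen, O=O
Why: The Schenck ene reaction of singlet oxygen should occur on the face of the tetrasubstituted alkene anti to the axial C8a methyl group with hydrogen abstraction from the C4 methyl group, giving the 4a-hydroperoxide with the exocyclic methylene, which the phosphine reduces to the alcohol trans to the angular methyl.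

Step 7
Reactants: 15 (4aR,6R,8aR)-4a-hydroxy-8a-methyl-4-methylidene-6-[(trimethylsilyl)ethynyl]octahydronaphthalen-1(2H)-one
Product: 17 (1S,4aR,6R,8aS)-6-ethynyl-8a-methyl-4-methylideneoctahydronaphthalene-1,4a(2H)-diol, via silylated diol 16 (not isolated)
Conditions: LiBH(s-Bu)3 (2.5 equiv), THF, −78 °C; then MeOH, K2CO3, rt
Reagents that add atoms: none
Why: The bulky hydride should attack the C1 ketone along the equatorial trajectory, because the axial face is blocked by the 1,3-diaxial C4a alkoxide, giving the axial (1S) alcohol, and methanolic carbonate then cleaves the alkynyl C–Si bond.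

Step 8
Reactants: 17 (1S,4aR,6R,8aS)-6-ethynyl-8a-methyl-4-methylideneoctahydronaphthalene-1,4a(2H)-diol
Product: 19 (1S,4aR,6R,8aS)-6-[(E)-1-iodoprop-1-en-2-yl]-8a-methyl-4-methylideneoctahydronaphthalene-1,4a(2H)-diol, via alkenylalane 18 (not isolated)
Conditions: AlMe3 (5 equiv), Cp2ZrCl2 (0.5 equiv), CH2Cl2, 0 °C to rt; then I2, THF, −30 °C
Reagents that add atoms: trimethylaluminium, C[Al](C)C; iodine, II
Why: Negishi carboalumination adds methyl and aluminium syn across the terminal alkyne (methyl to the internal carbon, the hydroxyls being masked as aluminium alkoxides), and iododealumination with retention gives the (E)-iodide.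

Step 9
Reactants: 19 (1S,4aR,6R,8aS)-6-[(E)-1-iodoprop-1-en-2-yl]-8a-methyl-4-methylideneoctahydronaphthalene-1,4a(2H)-diol
Product: 20 (1R,4aR,6R,8aR)-1-bromo-6-[(E)-1-iodoprop-1-en-2-yl]-8a-methyl-4-methylideneoctahydronaphthalen-4a(2H)-ol
Conditions: CBr4, PPh3, 2,6-lutidine, CH2Cl2, 0 to 40 °C
Reagents that add atoms: carbon tetrabromide, BrC(Br)(Br)Br
Why: In the Appel reaction bromide should displace the axial secondary oxyphosphonium group by SN2 along the equatorial vector with inversion, giving the equatorial (1R) bromide, while the tertiary allylic alcohol, which cannot undergo backside displacement, should stay.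

Step 10
Reactants: 21 2-methylbut-1-en-3-yne; 22 pinacolborane
Product: 23 (E)-4,4,5,5-tetramethyl-2-(3-methylbuta-1,3-dien-1-yl)-1,3,2-dioxaborolane
Conditions: Cp2Zr(H)Cl (5 mol %), Et3N (10 mol %), neat, 60 °C
Reagents that add atoms: none
Why: Zirconium hydride catalysed syn-hydroboration of the terminal alkyne with pinacolborane gives the (E)-alkenyl boronate and leaves the 1,1-disubstituted alkene alone.

Step 11
Reactants: 20 (1R,4aR,6R,8aR)-1-bromo-6-[(E)-1-iodoprop-1-en-2-yl]-8a-methyl-4-methylideneoctahydronaphthalen-4a(2H)-ol; 23 (E)-4,4,5,5-tetramethyl-2-(3-methylbuta-1,3-dien-1-yl)-1,3,2-dioxaborolane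
Product: 24 (1R,4aR,6R,8aR)-1-bromo-8a-methyl-4-methylidene-6-[(2E,4E)-6-methylhepta-2,4,6-trien-2-yl]octahydronaphthalen-4a(2H)-ol (target)
Conditions: Pd(PPh3)4 (5 mol %), aqueous K3PO4, THF, rt, dark
Reagents that add atoms: none
Why: Suzuki–Miyaura coupling joins the two alkenyl partners with retention of both geometries; zerovalent palladium should not insert into the unactivated secondary alkyl bromide, and the weak aqueous base should avoid the C4a alkoxide that could trigger Grob fragmentation.

Compound list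
1 | (R)-carvone, (5R)-2-methyl-5-(prop-1-en-2-yl)cyclohex-2-en-1-one | CC1=CC[C@H](CC1=O)C(C)=C | starting material
2 | lithium (5R)-2-methyl-5-(prop-1-en-2-yl)cyclohex-1-en-1-olate | CC1=C(O[Li])C[C@@H](CC1)C(C)=C | intermediate
3 | (5R)-2-methyl-5-(prop-1-en-2-yl)cyclohex-1-en-1-yl trifluoromethanesulfonate | CC1=C(OS(=O)(=O)C(F)(F)F)C[C@@H](CC1)C(C)=C | intermediate
4 | (5R)-5-acetyl-2-methylcyclohex-1-en-1-yl trifluoromethanesulfonate | CC1=C(OS(=O)(=O)C(F)(F)F)C[C@@H](CC1)C(C)=O | intermediate
5 | (5R)-5-[1-(diethoxyphosphoryloxy)ethenyl]-2-methylcyclohex-1-en-1-yl trifluoromethanesulfonate | CC1=C(OS(=O)(=O)C(F)(F)F)C[C@@H](CC1)C(=C)OP(=O)(OCC)OCC | intermediate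
6 | lithium acetylide of (5R)-5-ethynyl-2-methylcyclohex-1-en-1-yl trifluoromethanesulfonate | CC1=C(OS(=O)(=O)C(F)(F)F)C[C@@H](CC1)C#C[Li] | intermediate
7 | (5R)-2-methyl-5-[(trimethylsilyl)ethynyl]cyclohex-1-en-1-yl trifluoromethanesulfonate | CC1=C(OS(=O)(=O)C(F)(F)F)C[C@@H](CC1)C#C[Si](C)(C)C | intermediate
8 | (1-chloroethyl)trimethylsilane (racemic) | CC(Cl)[Si](C)(C)C | starting material
9 | [1-(trimethylsilyl)ethyl]magnesium chloride | CC([Mg]Cl)[Si](C)(C)C | intermediate
10 | trimethyl{(1R)-1-[(5R)-2-methyl-5-[(trimethylsilyl)ethynyl]cyclohex-1-en-1-yl]ethyl}silane | C[C@@H]([Si](C)(C)C)C1=C(C)CC[C@H](C1)C#C[Si](C)(C)C | intermediate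
11 | acryloyl chloride | C=CC(Cl)=O | starting material
12 | 1-[(1R,2E,4R)-2-ethylidene-1-methyl-4-[(trimethylsilyl)ethynyl]cyclohexyl]prop-2-en-1-one | C=CC(=O)[C@]1(C)CC[C@@H](C#C[Si](C)(C)C)C/C1=C\C | intermediate
13 | (6R,8aR)-4,8a-dimethyl-6-[(trimethylsilyl)ethynyl]-3,5,6,7,8,8a-hexahydronaphthalen-1(2H)-one | O=C1CCC(C)=C2C[C@H](C#C[Si](C)(C)C)CC[C@@]12C | intermediate
14 | (4aR,6R,8aR)-4a-hydroperoxy-8a-methyl-4-methylidene-6-[(trimethylsilyl)ethynyl]octahydronaphthalen-1(2H)-one | O=C1CCC(=C)[C@]2(OO)C[C@H](C#C[Si](C)(C)C)CC[C@@]12C | intermediate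
15 | (4aR,6R,8aR)-4a-hydroxy-8a-methyl-4-methylidene-6-[(trimethylsilyl)ethynyl]octahydronaphthalen-1(2H)-one | O=C1CCC(=C)[C@]2(O)C[C@H](C#C[Si](C)(C)C)CC[C@@]12C | intermediate
16 | (1S,4aR,6R,8aS)-8a-methyl-4-methylidene-6-[(trimethylsilyl)ethynyl]octahydronaphthalene-1,4a(2H)-diol | O[C@H]1CCC(=C)[C@]2(O)C[C@H](C#C[Si](C)(C)C)CC[C@@]12C | intermediate
17 | (1S,4aR,6R,8aS)-6-ethynyl-8a-methyl-4-methylideneoctahydronaphthalene-1,4a(2H)-diol | O[C@H]1CCC(=C)[C@]2(O)C[C@H](C#C)CC[C@@]12C | intermediate
18 | (E)-alkenyl(dimethyl)alane from 17, both hydroxyls as dimethylaluminium alkoxides | C[Al](C)O[C@H]1CCC(=C)[C@]2(O[Al](C)C)C[C@H](/C(C)=C/[Al](C)C)CC[C@@]12C | intermediate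
19 | (1S,4aR,6R,8aS)-6-[(E)-1-iodoprop-1-en-2-yl]-8a-methyl-4-methylideneoctahydronaphthalene-1,4a(2H)-diol | O[C@H]1CCC(=C)[C@]2(O)C[C@H](/C(C)=C/I)CC[C@@]12C | intermediate
20 | (1R,4aR,6R,8aR)-1-bromo-6-[(E)-1-iodoprop-1-en-2-yl]-8a-methyl-4-methylideneoctahydronaphthalen-4a(2H)-ol | Br[C@@H]1CCC(=C)[C@]2(O)C[C@H](/C(C)=C/I)CC[C@@]12C | intermediate
21 | 2-methylbut-1-en-3-yne | CC(=C)C#C | starting material
22 | pinacolborane, 4,4,5,5-tetramethyl-1,3,2-dioxaborolane | CC1(C)OBOC1(C)C | starting material
23 | (E)-4,4,5,5-tetramethyl-2-(3-methylbuta-1,3-dien-1-yl)-1,3,2-dioxaborolane | CC(=C)/C=C/B1OC(C)(C)C(C)(C)O1 | intermediate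
24 | (1R,4aR,6R,8aR)-1-bromo-8a-methyl-4-methylidene-6-[(2E,4E)-6-methylhepta-2,4,6-trien-2-yl]octahydronaphthalen-4a(2H)-ol | C=C(C)/C=C/C=C(\C)[C@@H]1CC[C@@]2(C)[C@H](Br)CCC(=C)[C@]2(O)C1 | target

Total step count: 11. Longest linear sequence: 10 steps (steps 1 to 9 and 11).

Steps most likely to fail

1. Step 5 (proposed new method). The domino may stop after the acylation, or be diverted by protodesilylation of the allylsilane, polymerisation of the vinyl ketone or chloride addition to it. The fallback sets out from compound 7 and comes back to the route at compound 13, using known reactions only. Negishi coupling of 7 with (5-ethoxy-5-oxopentan-2-yl)zinc iodide (Pd(OAc)2, CPhos, THF) should give ethyl 4-[(5R)-2-methyl-5-[(trimethylsilyl)ethynyl]cyclohex-1-en-1-yl]pentanoate F1, as both epimers at the chain carbon. Hydrolysis with LiOH should give 4-[(5R)-2-methyl-5-[(trimethylsilyl)ethynyl]cyclohex-1-en-1-yl]pentanoic acid F2. Activation with (CF3CO)2O and SnCl4 in CH2Cl2 should then effect the acylium–olefin cyclisation known from octalone syntheses (attack at the methyl-bearing alkene carbon, proton loss to the tetrasubstituted alkene). It should give 13 together with its epimer (6R,8aS)-4,8a-dimethyl-6-[(trimethylsilyl)ethynyl]-3,5,6,7,8,8a-hexahydronaphthalen-1(2H)-one F3, to be separated by chromatography. This fallback gives up the one-operation closure and the stereocontrol at C8a.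

2. Step 4. The hindered tetrasubstituted triflate may couple slowly, with β-hydride elimination and isomerisation of the secondary alkyl group or poor discrimination between the Grignard enantiomers. The fallback sets out from compound 7 and comes back at compound 10. Stille coupling of 7 with tributyl(1-ethoxyvinyl)stannane (Pd(PPh3)4, LiCl, THF) should give {[(1R)-3-(1-ethoxyethenyl)-4-methylcyclohex-3-en-1-yl]ethynyl}trimethylsilane F4. Dilute HCl should hydrolyse it to 1-[(5R)-2-methyl-5-[(trimethylsilyl)ethynyl]cyclohex-1-en-1-yl]ethan-1-one F5. Corey–Bakshi–Shibata reduction (oxazaborolidine enantiomer chosen for the S carbinol, BH3·SMe2) should give (1S)-1-[(5R)-2-methyl-5-[(trimethylsilyl)ethynyl]cyclohex-1-en-1-yl]ethan-1-ol F6. Methyl chloroformate and pyridine should give methyl (1S)-1-[(5R)-2-methyl-5-[(trimethylsilyl)ethynyl]cyclohex-1-en-1-yl]ethyl carbonate F7. Allylic silylation with Me3SiSiMe3 (Pd2(dba)3, LiCl, THF) at the less hindered allyl terminus, with net inversion, should then give 10.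

3. Step 9. Substitution at the neopentylic C1 may lose out to E2 elimination, to a 1,2-methyl shift on ionisation, or to reaction at the tertiary allylic alcohol. The fallback sets out from compound 19 and comes back at compound 20. 1,1′-Sulfonyldiimidazole and NaH in THF should tie the syn-1,3-diol into the cyclic sulfate (1S,4aR,6R,8aS)-6-[(E)-1-iodoprop-1-en-2-yl]-8a-methyl-4-methylideneoctahydronaphthalene-1,4a(2H)-diyl sulfate F8. LiBr in THF at 50 °C should open it at the secondary carbon C1 with inversion to lithium (1R,4aR,6R,8aR)-1-bromo-6-[(E)-1-iodoprop-1-en-2-yl]-8a-methyl-4-methylideneoctahydronaphthalen-4a(2H)-yl sulfate F9. Catalytic H2SO4 with one equivalent of water in THF should cleave the sulfate ester at sulfur to give 20.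

Further compounds
F1 | step 5 | ethyl 4-[(5R)-2-methyl-5-[(trimethylsilyl)ethynyl]cyclohex-1-en-1-yl]pentanoate (both chain epimers) | CCOC(=O)CCC(C)C1=C(C)CC[C@H](C1)C#C[Si](C)(C)C
F2 | step 5 | 4-[(5R)-2-methyl-5-[(trimethylsilyl)ethynyl]cyclohex-1-en-1-yl]pentanoic acid (both chain epimers) | OC(=O)CCC(C)C1=C(C)CC[C@H](C1)C#C[Si](C)(C)C
F3 | step 5 | (6R,8aS)-4,8a-dimethyl-6-[(trimethylsilyl)ethynyl]-3,5,6,7,8,8a-hexahydronaphthalen-1(2H)-one | O=C1CCC(C)=C2C[C@H](C#C[Si](C)(C)C)CC[C@]12C
F4 | step 4 | {[(1R)-3-(1-ethoxyethenyl)-4-methylcyclohex-3-en-1-yl]ethynyl}trimethylsilane | CCOC(=C)C1=C(C)CC[C@H](C1)C#C[Si](C)(C)C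
F5 | step 4 | 1-[(5R)-2-methyl-5-[(trimethylsilyl)ethynyl]cyclohex-1-en-1-yl]ethan-1-one | CC(=O)C1=C(C)CC[C@H](C1)C#C[Si](C)(C)C
F6 | step 4 | (1S)-1-[(5R)-2-methyl-5-[(trimethylsilyl)ethynyl]cyclohex-1-en-1-yl]ethan-1-ol | C[C@H](O)C1=C(C)CC[C@H](C1)C#C[Si](C)(C)C
F7 | step 4 | methyl (1S)-1-[(5R)-2-methyl-5-[(trimethylsilyl)ethynyl]cyclohex-1-en-1-yl]ethyl carbonate | C[C@H](OC(=O)OC)C1=C(C)CC[C@H](C1)C#C[Si](C)(C)C
F8 | step 9 | (1S,4aR,6R,8aS)-6-[(E)-1-iodoprop-1-en-2-yl]-8a-methyl-4-methylideneoctahydronaphthalene-1,4a(2H)-diyl sulfate (cyclic) | O=S1(=O)O[C@H]2CCC(=C)[C@]3(O1)C[C@H](/C(C)=C/I)CC[C@@]23C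
F9 | step 9 | lithium (1R,4aR,6R,8aR)-1-bromo-6-[(E)-1-iodoprop-1-en-2-yl]-8a-methyl-4-methylideneoctahydronaphthalen-4a(2H)-yl sulfate | Br[C@@H]1CCC(=C)[C@]2(OS(=O)(=O)[O-])C[C@H](/C(C)=C/I)CC[C@@]12C.[Li+]
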